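## Analysis of the target

The target (23) is a 3-arylcoumarin: a 2H-chromen-2-one with a methoxy group on C5 and a free hydroxyl on C7, joined through C3 to C6 of a 5-methoxy-2,2-dimethylchroman. It holds four rings in two bicyclic units, linked by one sp2–sp2 bond. There is no stereocentre, and the C3–C6 axis carries only small ortho groups (lactone carbonyl and H on one side, OMe and H on the other), so it rotates freely and no stereochemical question arises. The sensitive points are the lactone, which opens with hydroxide or alkoxide and is a Michael acceptor at C4, and the electron-rich benzo ring of the coumarin, which takes up electrophiles at C6 and C8. The 7-OH must also stay distinct from the 5-OMe from the start. The real difficulty is the chroman benzene ring: oxygen on C8a, alkyl on C4a, methoxy on C5 and the coumarin on C6 are contiguous, with hydrogen only on C7 and C8, and electrophilic substitution on a resorcinol derivative does not give this pattern selectively. Read from C8a, this ring is a phenol with an alkyl group ortho, an alkoxy group meta and an sp2 substituent para. That is the arrangement produced when a vinylketene released from a cyclobutenone combines with an alkynyl ether, and the strategy rests on it.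

## Retrosynthetic reasoning

The first cut is the O1–C2 bond of the dihydropyran ring of 23, which leads back to triol 22. The tertiary ether forms readily under acid through the tertiary cation, and no other hydroxyl of 22 can reach that cation in a five- or six-membered ring. The cut also turns the bicyclic chroman into a monocyclic phenol with a plain side chain. The forward reaction only has to ionise the tertiary alcohol without harming the lactone.

Triol 22 is traced, through 21, to 20, in which the tertiary alcohol is a triethylsilyl ether and the coumarin 7-OH a methoxymethyl ether. Both groups are there for the ring-forming step, where a free alcohol or a second free phenol would add to the ketene intermediates. Both fall in one acidic alcoholysis, so no separate deprotection chemistry is needed.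

The benzene ring of 20 is cut at three bonds, C8a–C4a, C5–C6 and C8a–C8 (chroman numbering). This gives cyclobutenone 9, which supplies C6, C7, C8 and C8a with the coumarin already on C6, and alkynyl ether 15, which supplies C4a with its side chain and C5 with its methoxy group. The forward path runs through 16, 17, 18 and 19. Cutting here, and not at the bond between the two ring systems, means that the place of every substituent follows from the connectivity of the partners and the polarisation of the alkyne, not from directing effects on a finished arene. The forward reaction must open 9 thermally without destroying it, join ketene and alkyne in the right orientation, and close the six-membered ring onto the vinyl terminus and not onto the coumarin.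

Cyclobutenone 9 is cut at the bond between coumarin C3 and the α-carbon of the enone, giving stannane 5 and bromoenone 8 for a Stille coupling under zerovalent palladium. The neutral conditions suit both the lactone and the strained enone, whereas a boron-based coupling would bring aqueous base. The tin is placed on the coumarin and the halogen on the four-membered ring because the α-bromoenone is the natural electrophile and 8 is reached in one operation.

Bromoenone 8 is traced to ketone 6 through dibromide 7: α-bromination, then loss of the β-bromide. Because the leaving group is already on C3 of 6, the position of the double bond is fixed.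

Stannane 5 comes from bromide 4 by palladium-catalysed exchange of halogen for tin. Bromide 4 is not made by brominating a finished coumarin, because the dioxygenated benzo ring would compete for the electrophile at C6 and C8. Instead the C3–C4 double bond and the lactone are formed together from salicylaldehyde 2 and a Wittig reagent that already carries the bromine, through 3. Aldehyde 2 comes from 1 by protecting the hydroxyl para to the formyl group, which is the more acidic one and is not held in a hydrogen bond.

Alkyne 15 is cut at its propargylic C–C bond into iodide 12 and acetylide 14, which is generated from chloroacetal 13. Iodide 12 comes from diol 10 by turning the primary hydroxyl into the iodide (11) and silylating the tertiary hydroxyl.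

## Alternatives that were turned down

Alternative 1: The pyranone ring of the coumarin is cut at C4–C4a and O1–C2. In the forward direction phloroglucinol (A1) and the α-formyl arylacetate A2 condense under acid in a Pechmann-type annulation to the 3-arylcoumarin A3.
- For it: the step is short and convergent, needs no protecting group on the coumarin, and the symmetry of A1 removes any regiochemical question in the ring closure.
- Against it: A3 has both the 5- and the 7-hydroxyl free, and the target carries its methyl on O5. The 7-hydroxyl is the more acidic and the more exposed, so three extra steps (protect O7, methylate O5, deprotect) would follow. A2 must itself come from a chroman with the same four contiguous substituents, so the main difficulty is only moved. The enolisable formyl ester and the electron-rich chroman are also exposed to strong acid.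
- Comparison: Alternative 1 is stronger on the step count of the coumarin half and avoids tin and a strained enone. The chosen strategy offers in its place an O5/O7 pattern that is differentiated from the first step and a regiocontrolled construction of the chroman arene.

Alternative 2: The chroman benzene ring is cut at C4a–C5 and C6–C7. In the forward direction the bicyclic 2-pyranone A4 acts as diene toward the coumarinyl methoxyalkyne A5 in a thermal [4+2] cycloaddition, and decarboxylative aromatisation of the bridged adduct gives A6.
- For it: it also builds the arene from non-aromatic pieces with the orientation set by alkyne polarisation. It is stronger than the chosen route on one point: the dihydropyran ring is already closed, so A6 needs only removal of the methoxymethyl group.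
- Against it: pyranone cycloadditions with alkynes need temperatures well above those of a cyclobutenone opening and prefer electron-poor alkynes. In A5 the nucleophilic alkyne carbon is conjugated to the coumarin and so deactivated, and the C3–C4 double bond of A5 could itself act as dienophile. A5 would also be hard to make and store, since a methoxyethynyl group would have to be coupled onto coumarin C3 and such conjugated ynol ethers hydrate easily.
- Comparison: the chosen strategy uses an alkyl-substituted ynol ether whose nucleophilicity is intact and runs at 80–110 °C. It pays one extra acid step for the pyran ring.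

Alternative 3: The lactone is cut at C2–C3 and C2–O1, so that the carbonyl carbon is inserted last. In the forward direction the (E)-2-hydroxystilbene A7 undergoes oxidative cyclocarbonylation with a divalent palladium catalyst and a quinone oxidant in a carbonylating atmosphere to give A8.
- For it: A7 is reachable by olefination and has the right geometry (the alkene hydrogen to be replaced is cis to the phenol ring). The benzyl ether leaves by hydrogenolysis, and the route is as convergent as the chosen one without tin or strained rings.
- Against it: 2-hydroxystilbenes under divalent palladium tend to undergo five-membered oxypalladation and β-hydride elimination, which here would give benzofuran A9. The phloroglucinol-type phenol is also exposed to the oxidant. The alkene carbon to be carbonylated is flanked by an ortho-methoxy aryl group. The chroman half of A7 still needs the contiguous pattern made by other means.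
- Comparison: Alternative 3 is as strong on convergence and stronger on atom economy at the carbonyl carbon. The chosen strategy instead solves the chroman arene itself and keeps oxidants away from the electron-rich rings.

Key step: step 9

Remark on the chemistry: 2,4-dihydroxy-6-methoxybenzaldehyde (1) and 3-bromocyclobutan-1-one (6) are taken as purchasable compounds, so the 5-O-methyl/7-OH pattern and the leaving group on the four-membered ring are bought, not made.

## Route

Step 1
Reactants: 1 2,4-dihydroxy-6-methoxybenzaldehyde
Product: 2 2-hydroxy-6-methoxy-4-(methoxymethoxy)benzaldehyde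
Conditions: MOMCl (1.1 equiv), iPr2NEt, CH2Cl2, 0 °C to rt
Reagents that add atoms: chloromethyl methyl ether, COCCl
Why: O-alkylation of a phenol (MOM protection); the 4-hydroxyl, para to the formyl group, is the more acidic and is not held in the hydrogen bond that deactivates the 2-hydroxyl, so one equivalent of the chloride should react there selectively.

Step 2
Reactants: 2 2-hydroxy-6-methoxy-4-(methoxymethoxy)benzaldehyde
Product: 4 3-bromo-5-methoxy-7-(methoxymethoxy)-2H-chromen-2-one, via bromoacrylate ester 3 (not isolated)
Conditions: Ph3P=C(Br)CO2Et, toluene, 110 °C; then PhNEt2, 200 °C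
Reagents that add atoms: ethyl bromo(triphenylphosphoranylidene)acetate, CCOC(=O)C(Br)=P(c1ccccc1)(c1ccccc1)c1ccccc1
Why: Wittig olefination with a stabilised bromo ylide gives acrylate 3; the isomer with the aryl group cis to the ester lactonises at once, and the other should isomerise in the hot amine solvent and then close (the Wittig route to coumarins). The bromine arrives with the ylide, so no electrophilic bromination of the electron-rich benzo ring at C6 or C8 is needed.

Step 3
Reactants: 4 3-bromo-5-methoxy-7-(methoxymethoxy)-2H-chromen-2-one
Product: 5 5-methoxy-7-(methoxymethoxy)-3-(trimethylstannyl)-2H-chromen-2-one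
Conditions: (Me3Sn)2, Pd(PPh3)4, toluene, 100 °C
Reagents that add atoms: hexamethyldistannane, C[Sn](C)(C)[Sn](C)(C)C
Why: Palladium-catalysed stannylation of a vinyl bromide: oxidative addition of zerovalent palladium into the activated C3–Br bond, transmetallation with the Sn–Sn reagent and reductive elimination. The neutral conditions leave the lactone and the MOM ether untouched.

Step 4
Reactants: 6 3-bromocyclobutan-1-one
Product: 8 2-bromocyclobut-2-en-1-one, via 2,3-dibromocyclobutan-1-one 7 (not isolated)
Conditions: Br2 (1.0 equiv), CH2Cl2, 0 °C; then Et3N (2.1 equiv), −20 °C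
Reagents that add atoms: bromine, BrBr
Why: α-Bromination through the enol gives dibromide 7; triethylamine then removes the more acidic proton on the bromine-bearing α-carbon and the enolate expels the β-bromide (E1cB), which leaves the remaining bromine on the α-carbon of the enone. The product should be kept cold in solution and used at once, because strained enones polymerise.

Step 5
Reactants: 5 5-methoxy-7-(methoxymethoxy)-3-(trimethylstannyl)-2H-chromen-2-one; 8 2-bromocyclobut-2-en-1-one
Product: 9 2-[5-methoxy-7-(methoxymethoxy)-2-oxo-2H-chromen-3-yl]cyclobut-2-en-1-one
Conditions: Pd2(dba)3, AsPh3, CuI (cat.), DMF, 25 °C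
Reagents that add atoms: none
Why: Stille coupling of an α-bromoenone with an alkenylstannane; the weakly bound arsine ligand and the CuI co-catalyst should allow transmetallation at room temperature, below the temperature at which the cyclobutenone opens. The stannane transfers its sp2 carbon in preference to methyl, and no base or water is present that could attack the lactone or the strained enone.

Step 6
Reactants: 10 3-methylbutane-1,3-diol
Product: 11 4-iodo-2-methylbutan-2-ol
Conditions: I2, PPh3, imidazole, CH2Cl2, 0 °C
Reagents that add atoms: iodine, II
Why: Appel iodination: the primary hydroxyl forms the alkoxyphosphonium ion and is displaced by iodide (SN2), while the hindered tertiary hydroxyl should not react at 0 °C.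

Step 7
Reactants: 11 4-iodo-2-methylbutan-2-ol
Product: 12 triethyl[(4-iodo-2-methylbutan-2-yl)oxy]silane
Conditions: Et3SiOTf, 2,6-lutidine, CH2Cl2, −78 to 0 °C
Reagents that add atoms: triethylsilyl trifluoromethanesulfonate, CC[Si](CC)(CC)OS(=O)(=O)C(F)(F)F
Why: Silylation of a tertiary alcohol with a silyl triflate and a non-nucleophilic pyridine base; the primary iodide is inert to these conditions. The silyl ether masks the alcohol against the acetylide of step 8 and the ketenes of step 9.

Step 8
Reactants: 13 2-chloro-1,1-dimethoxyethane; 12 triethyl[(4-iodo-2-methylbutan-2-yl)oxy]silane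
Product: 15 triethyl[(6-methoxy-2-methylhex-5-yn-2-yl)oxy]silane, via lithium methoxyacetylide 14 (not isolated)
Conditions: LiNEt2 (3 equiv per 13), THF, 0 °C; then 12, HMPA, −20 °C to rt; NaHCO3 work-up
Reagents that add atoms: none
Why: Three equivalents of LiNEt2 convert chloroacetal 13 into acetylide 14 by two eliminations (loss of methoxide, then of chloride) and a deprotonation; 14 then displaces the primary iodide of 12 (SN2 alkylation of an acetylide, helped by HMPA). The work-up is basic because ynol ethers hydrate under acid.

Step 9
Reactants: 9 2-[5-methoxy-7-(methoxymethoxy)-2-oxo-2H-chromen-3-yl]cyclobut-2-en-1-one; 15 triethyl[(6-methoxy-2-methylhex-5-yn-2-yl)oxy]silane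
Product: 20 3-[4-hydroxy-2-methoxy-3-(3-methyl-3-triethylsilyloxybutyl)phenyl]-5-methoxy-7-(methoxymethoxy)-2H-chromen-2-one, via vinylketene 16 (not isolated), via vinylcyclobutenone 17 (not isolated), via dienylketene 18 (not isolated), via cyclohexadienone 19 (not isolated)
Conditions: 15 (1.5 equiv), toluene, 80 °C then 110 °C, sealed tube, argon
Reagents that add atoms: none
Why: This is a Danheiser benzannulation: at about 80 °C cyclobutenone 9 should open by conrotatory 4π electrocyclic cleavage of its C1–C4 bond to vinylketene 16, which carries the coumarin on the ketene α-carbon. Ynol ether 15 then adds across the ketene C=C bond in a [2+2] cycloaddition in which its nucleophilic carbon β to oxygen bonds to the ketene carbonyl carbon (C8a–C4a) and its oxygen-bearing carbon to the ketene α-carbon (C5–C6), giving vinylcyclobutenone 17. A second 4π opening gives dienylketene 18, and the only ring formed, the benzene ring, closes by thermal disrotatory 6π electrocyclisation between the ketene carbon and the vinyl terminus (C8a–C8); dienone 19 tautomerises to phenol 20. The closest known reaction type is the thermal benzannulation of cyclobutenones with alkoxyalkynes to 2-alkyl-3-alkoxyphenols. No stereocentre is created in 20, and the quaternary carbon of 17 is only transient. The regioselectivity needed is secured by the methoxy group of 15, which polarises the triple bond and so places the side chain ortho, the methoxy group meta and the coumarin para to the new hydroxyl. The step also needs periselectivity in 18, closure onto the vinyl group and not onto the coumarin C3–C4 bond: the CH2 terminus is unhindered, whereas coumarin C4 is shielded by the peri 5-methoxy group and its use would interrupt the lactone conjugation, and the reversible opening of 17 returns the unproductive geometric isomer of 18. Loss of ring strain and aromatisation pull the sequence forward, and the O-methyl group of 15 has no β-hydrogen, so the alkyne should tolerate 110 °C without losing an alkene through a six-membered transition state.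

Step 10
Reactants: 20 3-[4-hydroxy-2-methoxy-3-(3-methyl-3-triethylsilyloxybutyl)phenyl]-5-methoxy-7-(methoxymethoxy)-2H-chromen-2-one
Product: 22 7-hydroxy-3-[4-hydroxy-3-(3-hydroxy-3-methylbutyl)-2-methoxyphenyl]-5-methoxy-2H-chromen-2-one, via methoxymethyl ether diol 21 (not isolated)
Conditions: HCl, MeOH, 0 to 40 °C
Reagents that add atoms: none
Why: Acid-catalysed methanolysis: the silyl ether should fall first (21), then the methoxymethyl acetal exchanges with the solvent, which also traps the formaldehyde unit as its dimethyl acetal so that it cannot alkylate the electron-rich rings. The lactone and both aryl methyl ethers are stable to dilute HCl in methanol. Any early closure of the tertiary alcohol onto the neighbouring phenol would only anticipate step 11.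

Step 11
Reactants: 22 7-hydroxy-3-[4-hydroxy-3-(3-hydroxy-3-methylbutyl)-2-methoxyphenyl]-5-methoxy-2H-chromen-2-one
Product: 23 7-hydroxy-5-methoxy-3-(5-methoxy-2,2-dimethyl-3,4-dihydro-2H-chromen-6-yl)-2H-chromen-2-one
Conditions: TsOH·H2O (0.2 equiv), 1,2-dichloroethane, 70 °C, dilute
Reagents that add atoms: none
Why: Acid-mediated cyclodehydration: the tertiary alcohol ionises to the tertiary carbocation, which the ortho phenol captures in a six-membered closure to the 2,2-dimethylchroman; any alkene formed by elimination re-protonates to the same cation. Only the C8a hydroxyl can reach the cation, the coumarin 7-OH and the methyl ethers are spectators, and no stereocentre is formed.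

## Compound list

1 | 2,4-dihydroxy-6-methoxybenzaldehyde | COc1cc(O)cc(O)c1C=O | starting material
2 | 2-hydroxy-6-methoxy-4-(methoxymethoxy)benzaldehyde | COCOc1cc(O)c(C=O)c(OC)c1 | intermediate
3 | ethyl 2-bromo-3-[2-hydroxy-6-methoxy-4-(methoxymethoxy)phenyl]prop-2-enoate (mixture of double-bond isomers; not isolated) | CCOC(=O)C(Br)=Cc1c(O)cc(OCOC)cc1OC | intermediate
4 | 3-bromo-5-methoxy-7-(methoxymethoxy)-2H-chromen-2-one | COCOc1cc(OC)c2cc(Br)c(=O)oc2c1 | intermediate
5 | 5-methoxy-7-(methoxymethoxy)-3-(trimethylstannyl)-2H-chromen-2-one | COCOc1cc(OC)c2cc([Sn](C)(C)C)c(=O)oc2c1 | intermediate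
6 | 3-bromocyclobutan-1-one | O=C1CC(Br)C1 | starting material
7 | 2,3-dibromocyclobutan-1-one (racemic, cis/trans mixture; not isolated) | O=C1CC(Br)C1Br | intermediate
8 | 2-bromocyclobut-2-en-1-one | O=C1CC=C1Br | intermediate
9 | 2-[5-methoxy-7-(methoxymethoxy)-2-oxo-2H-chromen-3-yl]cyclobut-2-en-1-one | COCOc1cc(OC)c2cc(C3=CCC3=O)c(=O)oc2c1 | intermediate
10 | 3-methylbutane-1,3-diol | CC(C)(O)CCO | starting material
11 | 4-iodo-2-methylbutan-2-ol | CC(C)(O)CCI | intermediate
12 | triethyl[(4-iodo-2-methylbutan-2-yl)oxy]silane | CC[Si](CC)(CC)OC(C)(C)CCI | intermediate
13 | 2-chloro-1,1-dimethoxyethane (chloroacetaldehyde dimethyl acetal) | COC(CCl)OC | starting material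
14 | lithium methoxyacetylide (not isolated) | [Li]C#COC | intermediate
15 | triethyl[(6-methoxy-2-methylhex-5-yn-2-yl)oxy]silane | COC#CCCC(C)(C)O[Si](CC)(CC)CC | intermediate
16 | 2-[5-methoxy-7-(methoxymethoxy)-2-oxo-2H-chromen-3-yl]buta-1,3-dien-1-one (vinylketene; not isolated) | C=CC(=C=O)c1cc2c(OC)cc(OCOC)cc2oc1=O | intermediate
17 | 4-ethenyl-3-methoxy-4-[5-methoxy-7-(methoxymethoxy)-2-oxo-2H-chromen-3-yl]-2-[3-methyl-3-(triethylsilyloxy)butyl]cyclobut-2-en-1-one (racemic; not isolated) | C=CC1(c2cc3c(OC)cc(OCOC)cc3oc2=O)C(=O)C(CCC(C)(C)O[Si](CC)(CC)CC)=C1OC | intermediate
18 | (3Z)-3-methoxy-4-[5-methoxy-7-(methoxymethoxy)-2-oxo-2H-chromen-3-yl]-2-[3-methyl-3-(triethylsilyloxy)butyl]hexa-1,3,5-trien-1-one (dienylketene; not isolated) | O=C=C(CCC(C)(C)O[Si](CC)(CC)CC)/C(OC)=C(\C=C)c1cc2c(OC)cc(OCOC)cc2oc1=O | intermediate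
19 | 3-methoxy-4-[5-methoxy-7-(methoxymethoxy)-2-oxo-2H-chromen-3-yl]-2-[3-methyl-3-(triethylsilyloxy)butyl]cyclohexa-2,4-dien-1-one (not isolated) | O=C1CC=C(c2cc3c(OC)cc(OCOC)cc3oc2=O)C(OC)=C1CCC(C)(C)O[Si](CC)(CC)CC | intermediate
20 | 3-[4-hydroxy-2-methoxy-3-(3-methyl-3-triethylsilyloxybutyl)phenyl]-5-methoxy-7-(methoxymethoxy)-2H-chromen-2-one | COCOc1cc(OC)c2cc(-c3ccc(O)c(CCC(C)(C)O[Si](CC)(CC)CC)c3OC)c(=O)oc2c1 | intermediate
21 | 3-[4-hydroxy-3-(3-hydroxy-3-methylbutyl)-2-methoxyphenyl]-5-methoxy-7-(methoxymethoxy)-2H-chromen-2-one (not isolated) | COCOc1cc(OC)c2cc(-c3ccc(O)c(CCC(C)(C)O)c3OC)c(=O)oc2c1 | intermediate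
22 | 7-hydroxy-3-[4-hydroxy-3-(3-hydroxy-3-methylbutyl)-2-methoxyphenyl]-5-methoxy-2H-chromen-2-one | COc1cc(O)cc2oc(=O)c(-c3ccc(O)c(CCC(C)(C)O)c3OC)cc12 | intermediate
23 | 7-hydroxy-5-methoxy-3-(5-methoxy-2,2-dimethyl-3,4-dihydro-2H-chromen-6-yl)-2H-chromen-2-one | COc1c(-c2cc3c(OC)cc(O)cc3oc2=O)ccc2c1CCC(C)(C)O2 | target

## Step count and least certain steps

Total: 11 steps. Longest linear sequence: 7 steps (steps 1, 2, 3, 5, 9, 10, 11).

Step 9 (key step). Two processes are most likely to go wrong. Vinylketene 16, stabilised by the conjugated, electron-poor coumarin, may be consumed by dimerisation or by acylating the product phenol faster than by the alkyne. Dienylketene 18 may also close onto the coumarin C3–C4 bond instead of the vinyl group. An excess of 15, slow addition of 9, and mild methanolysis of any aryl ester formed would be tried first. The fallback takes the coumarin out of the annulation. It sets out from 8 and 15: heating them in toluene at 80 °C should give 4-bromo-3-methoxy-2-[3-methyl-3-(triethylsilyloxy)butyl]phenol (F1) by the same cascade. A Stille coupling of F1 with stannane 5 (Pd(P(t-Bu)3)2, CsF, dioxane, 90 °C) then forms the bond to the coumarin and comes back to the route at 20.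

Step 5. The strained bromoenone 8 may polymerise or be attacked by nucleophiles before oxidative addition, the electron-poor stannane 5 may transmetallate slowly and lose tin by protonation, and product 9 is itself a reactive Michael acceptor. The fallback builds the four-membered ring on the coumarin and needs neither 5 nor 8; it sets out from bromide 4 and comes back to the route at 9. Coupling of 4 with the Reformatsky reagent BrZnCH2CO2Et (Pd2(dba)3, XPhos, THF, 50 °C) should give ethyl 2-[5-methoxy-7-(methoxymethoxy)-2-oxo-2H-chromen-3-yl]acetate (F2). Ester F2 is then hydrolysed with LiOH in aqueous THF, and mild acidification, which also recloses the lactone, gives 2-[5-methoxy-7-(methoxymethoxy)-2-oxo-2H-chromen-3-yl]acetic acid (F3). 1-Chloro-N,N,2-trimethylprop-1-en-1-amine converts F3 under neutral conditions into 2-[5-methoxy-7-(methoxymethoxy)-2-oxo-2H-chromen-3-yl]acetyl chloride (F4). Et3N in excess ethyl vinyl ether dehydrochlorinates F4 to 5-methoxy-7-(methoxymethoxy)-3-(2-oxoethenyl)-2H-chromen-2-one (F5), the aryl ketene, and F5 adds to the vinyl ether in a [2+2] cycloaddition to give 3-ethoxy-2-[5-methoxy-7-(methoxymethoxy)-2-oxo-2H-chromen-3-yl]cyclobutan-1-one (F6). DBU in CH2Cl2 at 0 °C then eliminates ethanol from F6 by an E1cB process to give 9.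

Step 4. Enol bromination of a four-membered ketone is slow and may go on to a second bromination, and 8 is volatile and polymerises easily. The fallback sets out from 6. Elimination with Bu3N gives cyclobut-2-en-1-one (F7), which is distilled. Bromine then adds across the C=C bond of F7, which can only give the 2,3-dibromide, and the route is rejoined at 7.

Step 2. The Wittig reaction should give mainly the isomer of 3 in which the aryl group is trans to the ester, and forcing its isomerisation at 200 °C may cost the bromine or the MOM group. The fallback uses an olefination whose geometry is already right for lactonisation; it sets out from 2 and comes back at 4. Silylation of 2 (t-BuMe2SiOTf, 2,6-lutidine) gives 2-(tert-butyldimethylsilyloxy)-6-methoxy-4-(methoxymethoxy)benzaldehyde (F8). Aldehyde F8 then undergoes a Horner–Wadsworth–Emmons reaction with ethyl 2-[bis(2,2,2-trifluoroethoxy)phosphoryl]-2-bromoacetate (t-BuOK, 18-crown-6, THF, −78 °C), which should give ethyl (E)-2-bromo-3-[2-(tert-butyldimethylsilyloxy)-6-methoxy-4-(methoxymethoxy)phenyl]prop-2-enoate (F9), with aryl and ester cis. Bu4NF in THF at 0 °C frees the phenoxide of F9, which displaces ethoxide and closes the lactone to 4.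

Step 8. Acetylide 14 may act as a base toward iodide 12 (E2) instead of as a nucleophile, and the ynol ether may hydrate during isolation. The fallback replaces the SN2 reaction by a strain-driven ring opening; it sets out from 11 and comes back at 15. NaH in THF closes 11 to 2,2-dimethyloxetane (F10). Acetylide 14, made from 13 as in step 8, opens F10 at its CH2–O carbon with BF3·OEt2 at −78 °C to give 6-methoxy-2-methylhex-5-yn-2-ol (F11), and Et3SiOTf with 2,6-lutidine silylates F11 to 15.

## Further compounds

F1 | step 9 | 4-bromo-3-methoxy-2-[3-methyl-3-(triethylsilyloxy)butyl]phenol | COc1c(Br)ccc(O)c1CCC(C)(C)O[Si](CC)(CC)CC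
F2 | step 5 | ethyl 2-[5-methoxy-7-(methoxymethoxy)-2-oxo-2H-chromen-3-yl]acetate | CCOC(=O)Cc1cc2c(OC)cc(OCOC)cc2oc1=O
F3 | step 5 | 2-[5-methoxy-7-(methoxymethoxy)-2-oxo-2H-chromen-3-yl]acetic acid | OC(=O)Cc1cc2c(OC)cc(OCOC)cc2oc1=O
F4 | step 5 | 2-[5-methoxy-7-(methoxymethoxy)-2-oxo-2H-chromen-3-yl]acetyl chloride | ClC(=O)Cc1cc2c(OC)cc(OCOC)cc2oc1=O
F5 | step 5 | 5-methoxy-7-(methoxymethoxy)-3-(2-oxoethenyl)-2H-chromen-2-one | O=C=Cc1cc2c(OC)cc(OCOC)cc2oc1=O
F6 | step 5 | 3-ethoxy-2-[5-methoxy-7-(methoxymethoxy)-2-oxo-2H-chromen-3-yl]cyclobutan-1-one (racemic, cis/trans mixture) | CCOC1CC(=O)C1c1cc2c(OC)cc(OCOC)cc2oc1=O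
F7 | step 4 | cyclobut-2-en-1-one | O=C1C=CC1
F8 | step 2 | 2-(tert-butyldimethylsilyloxy)-6-methoxy-4-(methoxymethoxy)benzaldehyde | COCOc1cc(OC)c(C=O)c(O[Si](C)(C)C(C)(C)C)c1
F9 | step 2 | ethyl (E)-2-bromo-3-[2-(tert-butyldimethylsilyloxy)-6-methoxy-4-(methoxymethoxy)phenyl]prop-2-enoate | CCOC(=O)/C(Br)=C\c1c(O[Si](C)(C)C(C)(C)C)cc(OCOC)cc1OC
F10 | step 8 | 2,2-dimethyloxetane | CC1(C)CCO1
F11 | step 8 | 6-methoxy-2-methylhex-5-yn-2-ol | COC#CCCC(C)(C)O
A1 | alternative 1 | benzene-1,3,5-triol (phloroglucinol) | Oc1cc(O)cc(O)c1
A2 | alternative 1 | ethyl 2-(5-methoxy-2,2-dimethylchroman-6-yl)-3-oxopropanoate | CCOC(=O)C(C=O)c1ccc2OC(C)(C)CCc2c1OC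
A3 | alternative 1 | 5,7-dihydroxy-3-(5-methoxy-2,2-dimethylchroman-6-yl)coumarin | O=c1oc2cc(O)cc(O)c2cc1-c1ccc2OC(C)(C)CCc2c1OC
A4 | alternative 2 | 2,2-dimethyl-3,4-dihydro-2H,5H-pyrano[3,2-c]pyran-5-one | O=c1occc2OC(C)(C)CCc12
A5 | alternative 2 | 5-methoxy-3-(methoxyethynyl)-7-(methoxymethoxy)coumarin | COC#Cc1cc2c(OC)cc(OCOC)cc2oc1=O
A6 | alternative 2 | 5-methoxy-3-(5-methoxy-2,2-dimethylchroman-6-yl)-7-(methoxymethoxy)coumarin | COCOc1cc(OC)c2cc(-c3ccc4OC(C)(C)CCc4c3OC)c(=O)oc2c1
A7 | alternative 3 | 5-(benzyloxy)-3-methoxy-2-[(E)-2-(5-methoxy-2,2-dimethylchroman-6-yl)ethenyl]phenol | COc1cc(OCc2ccccc2)cc(O)c1/C=C/c1ccc2OC(C)(C)CCc2c1OC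
A8 | alternative 3 | 7-benzyloxy-5-methoxy-3-(5-methoxy-2,2-dimethylchroman-6-yl)coumarin | COc1cc(OCc2ccccc2)cc2oc(=O)c(-c3ccc4OC(C)(C)CCc4c3OC)cc12
A9 | alternative 3 | 6-(benzyloxy)-4-methoxy-2-(5-methoxy-2,2-dimethylchroman-6-yl)benzofuran | COc1cc(OCc2ccccc2)cc2oc(-c3ccc4OC(C)(C)CCc4c3OC)cc12
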